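**Plan**
1. Retrosynthesis: the last cuts are the two O–Si bonds and the aryl–prenyl bond (Stille). The CH=CH bond of the pyran (ring D) is then cut to a dialdehyde.
2. The dialdehyde goes back through its C10–O bond (tertiary alkoxide on a β-chlorovinyl aldehyde) and its C11–CHO bond (Vilsmeier–Haack–Arnold) to a dibenzo[b,f]oxepin-10(11H)-one. The ketone goes back through its C10–aryl bond (Friedel–Crafts) and the diaryl ether C–O bond (Ullmann) to compounds 1 and 2.
3. Forward order: diaryl ether, then the oxepinone (ring C), then bromine on ring A as the handle for the prenyl group, then ring D, then prenyl, then free phenols.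
4. Enabling feature: in ring D both CH carbons sit next to hydrogen-free atoms (the C(CH3)2 carbon and C11), so each can be carried as a non-enolisable aldehyde. The C10=C11 enol ether bond of ring C holds the two formyl groups cis and six atoms apart.
5. Two electrophilic carbonyl carbons of like polarity are therefore joined by low-valent titanium through ketyl radicals (McMurry coupling), which gives the ring D diene directly.
6. Stereochemistry: the target has no stereocentre. The cis CH=CH is enforced by ring D and the C10=C11 geometry by ring C.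

Key step: step 9

Remark: dibenzo[b,f]oxepine numbering is used (O5; C10 bonded to ring B; C11 bonded to ring A). Ring A is the benzo ring that ends up prenylated, ring B the other benzo ring. Compound 1 is assumed to be purchasable.

**Step 1**
Reactants: 1 2-(2-bromo-4-methoxyphenyl)acetic acid; 2 3-methoxyphenol
Product: 3 2-[4-methoxy-2-(3-methoxyphenoxy)phenyl]acetic acid
Conditions: CuI (cat.), N,N-dimethylglycine, Cs2CO3, dioxane, 100 °C; then aq. HCl
Reagents that add atoms: none
Why: Ullmann diaryl ether synthesis, in which the copper phenoxide of 2 should couple with the aryl bromide of 1, helped by the ortho carboxymethyl group as its carboxylate.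

**Step 2**
Reactants: 3 2-[4-methoxy-2-(3-methoxyphenoxy)phenyl]acetic acid
Product: 4 3,7-dimethoxydibenzo[b,f]oxepin-10(11H)-one
Conditions: polyphosphoric acid, 90 °C
Reagents that add atoms: none
Why: intramolecular Friedel–Crafts acylation, in which the acylium ion should attack the 3-methoxyphenoxy ring at the less hindered of the two positions ortho to the ether oxygen (para to OMe), closing ring C with the carbonyl on the ring B side.

**Step 3**
Reactants: 4 3,7-dimethoxydibenzo[b,f]oxepin-10(11H)-one
Product: 5 2-bromo-3,7-dimethoxydibenzo[b,f]oxepin-10(11H)-one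
Conditions: NBS (1.05 equiv), MeCN, 0 °C to rt, dark
Reagents that add atoms: N-bromosuccinimide, O=C1CCC(=O)N1Br
Why: electrophilic aromatic bromination, which should select ring A (a resorcinol diether not conjugated to the ketone) over ring B (its oxygens are tied to the C10 carbonyl as a vinylogous ester), and C2 (ortho to OMe, para to the ether oxygen) over the crowded C4.

**Step 4**
Reactants: 5 2-bromo-3,7-dimethoxydibenzo[b,f]oxepin-10(11H)-one
Product: 6 2-bromo-3,7-dihydroxydibenzo[b,f]oxepin-10(11H)-one
Conditions: BBr3, CH2Cl2, −78 °C to rt; then water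
Reagents that add atoms: none
Why: Lewis-acid O-demethylation of aryl methyl ethers (bromide attack at methyl), which should leave the diaryl ether, ketone and aryl bromide untouched.

**Step 5**
Reactants: 6 2-bromo-3,7-dihydroxydibenzo[b,f]oxepin-10(11H)-one
Product: 7 2-bromo-3,7-bis[(triisopropylsilyl)oxy]dibenzo[b,f]oxepin-10(11H)-one
Conditions: i-Pr3SiCl, imidazole, DMF, rt to 40 °C
Reagents that add atoms: chlorotriisopropylsilane, CC(C)[Si](Cl)(C(C)C)C(C)C
Why: phenol silylation; the triisopropylsilyl ethers are chosen because they should survive POCl3/DMF, alkoxide, periodate and low-valent titanium and leave with fluoride at the end.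

**Step 6**
Reactants: 7 2-bromo-3,7-bis[(triisopropylsilyl)oxy]dibenzo[b,f]oxepin-10(11H)-one
Product: 9 2-bromo-10-chloro-3,7-bis[(triisopropylsilyl)oxy]dibenzo[b,f]oxepine-11-carbaldehyde, via chlorovinyl iminium chloride 8 (not isolated)
Conditions: POCl3, DMF, 1,2-dichloroethane, 0 to 60 °C; then aq. NaOAc
Reagents that add atoms: N,N-dimethylformamide, CN(C)C=O; phosphoryl chloride, O=P(Cl)(Cl)Cl; water, O
Why: Vilsmeier–Haack–Arnold chloroformylation, in which the enol should attack the chloroiminium ion at C11 (the only α-carbon) while the C10 oxygen is exchanged for chloride, so that hydrolysis of 8 gives Cl on C10 (ring B side) and CHO on C11 (ring A side).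

**Step 7**
Reactants: 9 2-bromo-10-chloro-3,7-bis[(triisopropylsilyl)oxy]dibenzo[b,f]oxepine-11-carbaldehyde; 10 2-methylbut-3-en-2-ol
Product: 11 2-bromo-10-[(2-methylbut-3-en-2-yl)oxy]-3,7-bis[(triisopropylsilyl)oxy]dibenzo[b,f]oxepine-11-carbaldehyde
Conditions: 10, KN(SiMe3)2, THF, −40 °C; then 9, −40 to 0 °C
Reagents that add atoms: none
Why: vinylic nucleophilic substitution by addition–elimination of the potassium tert-alkoxide at C10 of the vinylogous acid chloride, which fixes the ring D oxygen on C10; the temperature is held at or below 0 °C so that the allyl vinyl ether formed does not undergo a Claisen shift.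

**Step 8**
Reactants: 11 2-bromo-10-[(2-methylbut-3-en-2-yl)oxy]-3,7-bis[(triisopropylsilyl)oxy]dibenzo[b,f]oxepine-11-carbaldehyde
Product: 13 2-bromo-10-[(2-methyl-1-oxopropan-2-yl)oxy]-3,7-bis[(triisopropylsilyl)oxy]dibenzo[b,f]oxepine-11-carbaldehyde, via vicinal diol 12 (not isolated)
Conditions: OsO4 (cat.), NaIO4, 2,6-lutidine, dioxane/water, rt
Reagents that add atoms: osmium tetroxide, O=[Os](=O)(=O)=O; sodium periodate, [Na+].[O-]I(=O)(=O)=O
Why: Lemieux–Johnson oxidation, in which OsO4 should dihydroxylate only the monosubstituted vinyl group (the tetrasubstituted, formyl-deactivated C10=C11 bond is inert) and NaIO4 cleaves diol 12 to the non-enolisable α-alkoxy aldehyde.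

**Step 9**
Reactants: 13 2-bromo-10-[(2-methyl-1-oxopropan-2-yl)oxy]-3,7-bis[(triisopropylsilyl)oxy]dibenzo[b,f]oxepine-11-carbaldehyde
Product: 15 bromo bis-silyl ether of the tetracycle (2,2-dimethyl-2H-pyran fused across C10–C11 of 2-bromo-3,7-bis[(triisopropylsilyl)oxy]dibenzo[b,f]oxepine, pyran oxygen on C10, CH=CH on C11), via titanium pinacolate 14 (not isolated)
Conditions: TiCl4, Zn, pyridine, THF, reflux; slow addition of 13 (high dilution); then aq. K2CO3
Reagents that add atoms: none
Why: Low-valent titanium should transfer single electrons to the formyl groups (the conjugated 11-formyl group first), the two ketyl carbons then join to the titanium-bound 1,2-diolate 14, and at reflux both C–O bonds are cleaved on titanium to leave the CH=CH bond. The closest known reaction type is the intramolecular McMurry coupling of dialdehydes and of oxygen-tethered carbonyl pairs to cyclic alkenes, 1,3-dienes and 2H-chromenes. Ring D is closed in a 6-exo-trig mode by C–C bond formation between the two formyl carbons; attack at C10 instead would need a four-membered ring. No stereocentre remains, because the two carbinol centres of 14 are erased on deoxygenation and the cis geometry of the new alkene is enforced by the six-membered ring. The step needs ring closure to win over intermolecular coupling and over reductive loss of the α-alkoxy group. Slow addition at high dilution, the cis hold of the C10=C11 bond on both formyl groups, the absence of any enolisable hydrogen (C(CH3)2 and C11) and the pyridine buffer should secure this.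

**Step 10**
Reactants: 15 bromo bis-silyl ether of the tetracycle; 16 tributyl(3-methylbut-2-en-1-yl)stannane
Product: 17 bis(triisopropylsilyl) ether of the target
Conditions: Pd(PPh3)4 (cat.), DMF, 100 °C
Reagents that add atoms: none
Why: Stille coupling, in which oxidative addition of zerovalent palladium into the C2–Br bond, transmetalation with the prenylstannane and reductive elimination should give the linear prenyl arene.

**Step 11**
Reactants: 17 bis(triisopropylsilyl) ether of the target
Product: 18 target
Conditions: Bu4NF, AcOH, THF, 0 °C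
Reagents that add atoms: none
Why: fluoride cleavage of both aryl silyl ethers, buffered with acetic acid so that neither acid nor strong base should reach the dienyl ether of ring D or the prenyl group.

**Compound list**
1 | 2-(2-bromo-4-methoxyphenyl)acetic acid | COc1ccc(CC(=O)O)c(Br)c1 | starting material
2 | 3-methoxyphenol | COc1cccc(O)c1 | starting material
3 | 2-[4-methoxy-2-(3-methoxyphenoxy)phenyl]acetic acid | COc1cccc(Oc2cc(OC)ccc2CC(=O)O)c1 | intermediate
4 | 3,7-dimethoxydibenzo[b,f]oxepin-10(11H)-one | O=C1Cc2ccc(OC)cc2Oc2cc(OC)ccc12 | intermediate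
5 | 2-bromo-3,7-dimethoxydibenzo[b,f]oxepin-10(11H)-one | O=C1Cc2cc(Br)c(OC)cc2Oc2cc(OC)ccc12 | intermediate
6 | 2-bromo-3,7-dihydroxydibenzo[b,f]oxepin-10(11H)-one | O=C1Cc2cc(Br)c(O)cc2Oc2cc(O)ccc12 | intermediate
7 | 2-bromo-3,7-bis[(triisopropylsilyl)oxy]dibenzo[b,f]oxepin-10(11H)-one | O=C1Cc2cc(Br)c(O[Si](C(C)C)(C(C)C)C(C)C)cc2Oc2cc(O[Si](C(C)C)(C(C)C)C(C)C)ccc12 | intermediate
8 | N-{[2-bromo-10-chloro-3,7-bis(triisopropylsilyloxy)dibenzo[b,f]oxepin-11-yl]methylidene}-N-methylmethanaminium chloride | C[N+](C)=CC1=C(Cl)c2ccc(O[Si](C(C)C)(C(C)C)C(C)C)cc2Oc2cc(O[Si](C(C)C)(C(C)C)C(C)C)c(Br)cc12.[Cl-] | intermediate (not isolated)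
9 | 2-bromo-10-chloro-3,7-bis[(triisopropylsilyl)oxy]dibenzo[b,f]oxepine-11-carbaldehyde | O=CC1=C(Cl)c2ccc(O[Si](C(C)C)(C(C)C)C(C)C)cc2Oc2cc(O[Si](C(C)C)(C(C)C)C(C)C)c(Br)cc12 | intermediate
10 | 2-methylbut-3-en-2-ol | CC(C)(O)C=C | starting material
11 | 2-bromo-10-[(2-methylbut-3-en-2-yl)oxy]-3,7-bis[(triisopropylsilyl)oxy]dibenzo[b,f]oxepine-11-carbaldehyde | O=CC1=C(OC(C)(C)C=C)c2ccc(O[Si](C(C)C)(C(C)C)C(C)C)cc2Oc2cc(O[Si](C(C)C)(C(C)C)C(C)C)c(Br)cc12 | intermediate
12 | 2-bromo-10-[(3,4-dihydroxy-2-methylbutan-2-yl)oxy]-3,7-bis[(triisopropylsilyl)oxy]dibenzo[b,f]oxepine-11-carbaldehyde (racemic, configuration not defined) | O=CC1=C(OC(C)(C)C(O)CO)c2ccc(O[Si](C(C)C)(C(C)C)C(C)C)cc2Oc2cc(O[Si](C(C)C)(C(C)C)C(C)C)c(Br)cc12 | intermediate (not isolated)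
13 | 2-bromo-10-[(2-methyl-1-oxopropan-2-yl)oxy]-3,7-bis[(triisopropylsilyl)oxy]dibenzo[b,f]oxepine-11-carbaldehyde | O=CC1=C(OC(C)(C)C=O)c2ccc(O[Si](C(C)C)(C(C)C)C(C)C)cc2Oc2cc(O[Si](C(C)C)(C(C)C)C(C)C)c(Br)cc12 | intermediate
14 | titanium-bound pinacolate of ring D, drawn as the free 3,4-diol of the 3,4-dihydro-2H-pyran (mixture of diastereomers; both centres are erased in the same step) | CC1(C)OC2=C(C(O)C1O)c1cc(Br)c(O[Si](C(C)C)(C(C)C)C(C)C)cc1Oc1cc(O[Si](C(C)C)(C(C)C)C(C)C)ccc12 | intermediate (not isolated)
15 | bromo bis-silyl ether of the tetracycle (ring D fused across C10–C11, Br at C2 of ring A, silyl ethers at C3 and C7) | CC1(C)C=CC2=C(O1)c1ccc(O[Si](C(C)C)(C(C)C)C(C)C)cc1Oc1cc(O[Si](C(C)C)(C(C)C)C(C)C)c(Br)cc12 | intermediate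
16 | tributyl(3-methylbut-2-en-1-yl)stannane | CCCC[Sn](CCCC)(CCCC)CC=C(C)C | starting material
17 | bis(triisopropylsilyl) ether of the target | CC1(C)C=CC2=C(O1)c1ccc(O[Si](C(C)C)(C(C)C)C(C)C)cc1Oc1cc(O[Si](C(C)C)(C(C)C)C(C)C)c(CC=C(C)C)cc12 | intermediate
18 | target (achiral) | CC(C)=CCc1cc2c(cc1O)Oc1cc(O)ccc1C1=C2C=CC(C)(C)O1 | target

**Count**
Total steps: 11. Longest linear sequence: 11 steps (from 1 to 18).

**Steps most likely to fail, with fallbacks**

Step 9. Risk: the ketyl at the aliphatic formyl group may expel the oxygen on its α-carbon (the leaving group is a stabilised enolate) before C–C coupling, or the reaction may stall at the pinacolate or couple between molecules. Fallback by alkene metathesis instead of carbonyl coupling, setting out from 11: Wittig methylenation of the 11-formyl group (Ph3P=CH2, THF, −78 to 0 °C) should give 2-bromo-11-ethenyl-10-[(2-methylbut-3-en-2-yl)oxy]-3,7-bis[(triisopropylsilyl)oxy]dibenzo[b,f]oxepine F1. Ring-closing metathesis (second-generation Grubbs catalyst, CH2Cl2, 40 °C) should then form the same CH=CH bond and return to the route at 15.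

Step 7. Risk: addition–elimination at the hindered C10 may be slower than attack of the alkoxide on the formyl group or on silicon of the aryl silyl ethers, and the product may undergo a [3,3] shift on warming. Fallback that builds ring D through other bonds, setting out from 7: Knoevenagel-type condensation with 3-methylbut-2-enal (ethylenediammonium diacetate, toluene, 80 °C) should give 2-bromo-11-(3-methylbut-2-en-1-ylidene)-3,7-bis[(triisopropylsilyl)oxy]dibenzo[b,f]oxepin-10(11H)-one F2. The isomer of F2 with the dienyl chain syn to the ketone oxygen should close by oxa-6π electrocyclisation, with the other isomer equilibrating under the amine conditions, and the route is rejoined at 15.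

Step 10. Risk: allylic transposition during transmetalation may give the 1,1-dimethylallyl isomer, and oxidative addition at the hindered, electron-rich bromide may be slow enough for protodebromination to compete. Fallback in two operations, setting out from 15: Stille coupling with allyltributylstannane (Pd(PPh3)4, DMF, 100 °C), where transposition is without consequence, should give the 2-allyl bis(triisopropylsilyl) ether of the tetracycle F3. Olefin cross-metathesis with 2-methylbut-2-ene (second-generation Grubbs catalyst, CH2Cl2, rt to 40 °C) should convert allyl into prenyl and return to the route at 17.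

**Further compounds**
F1 | step 9 | 2-bromo-11-ethenyl-10-[(2-methylbut-3-en-2-yl)oxy]-3,7-bis[(triisopropylsilyl)oxy]dibenzo[b,f]oxepine | C=CC1=C(OC(C)(C)C=C)c2ccc(O[Si](C(C)C)(C(C)C)C(C)C)cc2Oc2cc(O[Si](C(C)C)(C(C)C)C(C)C)c(Br)cc12
F2 | step 7 | 2-bromo-11-(3-methylbut-2-en-1-ylidene)-3,7-bis[(triisopropylsilyl)oxy]dibenzo[b,f]oxepin-10(11H)-one (drawn as the isomer that cyclises, chain syn to C=O) | CC(C)=C/C=C1\C(=O)c2ccc(O[Si](C(C)C)(C(C)C)C(C)C)cc2Oc2cc(O[Si](C(C)C)(C(C)C)C(C)C)c(Br)cc12
F3 | step 10 | 2-allyl analogue of 17 (prop-2-en-1-yl at C2 of ring A, silyl ethers at C3 and C7, ring D in place) | C=CCc1cc2c(cc1O[Si](C(C)C)(C(C)C)C(C)C)Oc1cc(O[Si](C(C)C)(C(C)C)C(C)C)ccc1C1=C2C=CC(C)(C)O1
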